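- At 25 min this flask has stood 2.08 times as long as at its last reading, so I need to know where it stops.

| setting | midnight | summer | flask |
|---|---|---|---|
| left-handed substrate | 0.10 M | 0.067 M | 0.10 M |
| right-handed substrate | 0.10 M | 0.067 M | 0.10 M |
| coupling partner | 0.22 M (fed, over 80 s) | 0.22 M (fed, over 80 s) | 0.220 M (fed, over 80 s) |
| free catalyst | 0.50 mM | 0.50 mM | 0.50 mM |
| racemization catalyst | 2.5 mM | 2.5 mM | 2.5 mM |
| remark | the very flask that is asked about, followed so far | run made earlier |  |
| time |  |  | 25 min |

- midnight (time / min: left-handed product / %, left-handed substrate / %): 0.667: 16, 37; 2.00: 44, 11; 4.00: 53, 1; 5.00: 54, 4; 8.00: 60, 2; 10.0: 58, 1; 12.0: 60, 0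
- summer (time / min: left-handed product / %, left-handed substrate / %): 0.500: 9, 42; 1.50: 44, 10; 3.00: 53, 2; 4.00: 58, 3; 6.00: 59, 0; 8.00: 60, 0; 10.0: 57, 0

(readings scatter by 1.5 percentage points)

- which holds at 25 min: what has brought the reaction to rest, or that it has not come to rest (it is still moving / all of the left-handed substrate has reacted / forward and back rates have come level / the coupling partner has run out first / no working catalyst is left)
- amount of left-handed product at 25 min, in percent of the left-handed substrate and right-handed substrate together charged
- amount of left-handed product if the flask were left three thousand times as long, in percent of the left-handed substrate and right-handed substrate together charged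

- I count turnovers, assuming that each turn of the free catalyst spends one coupling partner on one substrate. The partner cover, [coupling partner] charged over [left-handed substrate] plus [right-handed substrate] charged, is 1.10 here.
- The partner charge comes first: the summer run has a cover of 1.64, yet left-handed product reads 60% there and 60% here. A cover above one makes substrate the limiting reagent on my count, with 9.09% of the partner to spare.
- Time comes next: the midnight readings go 60%, 58%, 60% from 8.00 min to 12.0 min, against a scatter of 1.5 percentage points, so I expect little from waiting.
- Both catalysts have the same charges in both runs, so these runs do not show what a slip in either does.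
- Now the number: the last three midnight readings average 59.3%, which I commit to at both times. Left-handed substrate reads 0% at 12.0 min, so, within the scatter, I say it has reacted by 25 min.
- The forecast gives 59.5% and 60%, close to mine, but parts from me on the end with "no working catalyst is left", holding that “racemization has stopped”.
- The flask ends thus: all of the left-handed substrate has reacted; left-handed product stands at 59.4% at 25 min and 59.4% after the long wait.

    left-handed substrate + racemization catalyst ⇌ right-handed substrate + racemization catalyst, rate k1*[racemization catalyst]*[left-handed substrate] forward; the back reaction follows from the equilibrium constant (k = 4.58 L mol⁻¹ s⁻¹)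
    coupling partner + free catalyst + right-handed substrate → free catalyst + right-handed product (k = 254 L² mol⁻² s⁻¹)
    coupling partner + free catalyst + left-handed substrate → free catalyst + left-handed product (k = 448 L² mol⁻² s⁻¹)

- At 25.0 min in this flask, the forward racemization step alone gives left-handed substrate a half-life of 1.0 min, shorter than the 4.5 min that coupling gives right-handed substrate, and the two stand at 0.0290% and 0.0316%. The cover's 9.09% of spare partner stands beside 9.1% left in this flask. A neighbour flask with 0.055 M of coupling partner has a cover of 0.275; at 25.0 min its partner stands at 0%, and left-handed product 17.3% with right-handed product 10.2% make 27.5%.

All runs are simulated on assumed constants; scatter was added.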